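Ring A of the upper flavan carries O1 on C8a and C4 on the neighbouring C4a, and only the 7-hydroxyl besides. Two adjacent ring carbons, one bonded to O and one to C, are what a benzyne leaves after it has taken up a C=O group.
Target ⇒ (debenzylation) hepta-O-benzyl all-cis flavan-3-ol ⇒ (C2, C3 and C4 fixed together by a dynamic kinetic reduction) 4-arylflavan-3-one ⇒ (hydroboration, oxidation) 4-arylflav-3-ene.
Flav-3-ene ⇒ 3-bromo-5-benzyloxybenzyne + 8-cinnamoyl-type enone of epicatechin. O1–C8a, C4–C4a and O1–C2 form in one operation; a bromine at C5 steers the aryne and is removed directly afterwards.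
Enone ⇒ 8-lithio-penta-O-benzylepicatechin + a Weinreb cinnamamide. Aryne precursor ⇒ 3,5-dibromophenol, by silylation between the two bromines and exchange of one bromine for oxygen.
Ring order: rings A and B and the whole lower unit (rings D, E, F) are bought; ring C is the only ring formed, in the key step.

Key step: step 10

Stereochemical reading: the upper unit is (2R,3R,4S). This places the C2 aryl group, the 3-hydroxyl and the C4 aryl group on one face of ring C (2,3-cis-3,4-cis, a 4α→8 link). The lower unit is (2R,3R), that is (−)-epicatechin.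
Assumption: in the transfer hydrogenation the diaryl-substituted C4 flank of the flavan-3-one is taken to play the part of the aryl group in the usual Noyori–Ikariya model, which assigns the (S,S)-TsDPEN ligand to the 3R alcohol.

Step 1
Reactants: 1 3,5-dibromophenol
Product: 2 1-(benzyloxy)-3,5-dibromobenzene
Conditions: BnBr, K2CO3, acetone, reflux
Reagents that add atoms: benzyl bromide, BrCc1ccccc1
Why: Williamson ether synthesis on the only acidic OH, with the aryl bromides inert to K2CO3.

Step 2
Reactants: 2 1-(benzyloxy)-3,5-dibromobenzene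
Product: 4 [4-(benzyloxy)-2,6-dibromophenyl]trimethylsilane, via aryllithium 3 (not isolated)
Conditions: LiN(i-Pr)2, TMSCl (present from the start), THF, −78 °C
Reagents that add atoms: chlorotrimethylsilane, C[Si](C)(C)Cl; lithium diisopropylamide, [Li]N(C(C)C)C(C)C (lithium, in 3 only)
Why: Deprotonative ortho-lithiation with in situ silyl trapping, in which the C–H flanked by two bromines is the most acidic ring position, the amide base does not exchange bromine, and TMSCl should capture 3 before LiBr loss or halogen migration.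

Step 3
Reactants: 4 [4-(benzyloxy)-2,6-dibromophenyl]trimethylsilane
Product: 7 5-(benzyloxy)-3-bromo-2-(trimethylsilyl)phenol, via aryllithium 5 (not isolated), via dimethyl arylboronate 6 (not isolated)
Conditions: n-BuLi (1 equiv), THF, −78 °C; B(OMe)3, −78 °C → rt; 30% aq H2O2, 0 °C → rt
Reagents that add atoms: n-butyllithium, [Li]CCCC (lithium, in 5 only); trimethyl borate, COB(OC)OC (boron and methoxy groups, in 6 only); hydrogen peroxide, OO
Why: Bromine–lithium exchange on one of two equivalent bromines raises no regiochemical question and leaves Li meta to the other bromine (so no aryne forms), and borylation with boronate oxidation (aryl shift from B to O) turns C–Br into C–OH without touching silicon.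

Step 4
Reactants: 7 5-(benzyloxy)-3-bromo-2-(trimethylsilyl)phenol
Product: 8 5-(benzyloxy)-3-bromo-2-(trimethylsilyl)phenyl trifluoromethanesulfonate
Conditions: Tf2O, pyridine, CH2Cl2, 0 °C
Reagents that add atoms: trifluoromethanesulfonic anhydride, O=S(=O)(OS(=O)(=O)C(F)(F)F)C(F)(F)F
Why: O-sulfonylation of the phenol under non-acidic conditions (no protodesilylation) completes the ortho-silylaryl triflate.

Step 5
Reactants: 9 (−)-epicatechin
Product: 10 5,7,3',4'-tetra-O-benzyl-(−)-epicatechin
Conditions: BnBr, K2CO3, DMF, 0 °C → rt, Ar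
Reagents that add atoms: benzyl bromide, BrCc1ccccc1
Why: Williamson etherification of the four phenols only, because K2CO3 does not deprotonate the secondary 3-OH, and low temperature under argon should keep C2 and C3 (2R,3R) intact.

Step 6
Reactants: 10 5,7,3',4'-tetra-O-benzyl-(−)-epicatechin
Product: 11 8-bromo-5,7,3',4'-tetra-O-benzyl-(−)-epicatechin
Conditions: NBS (1 equiv), CH2Cl2, −78 °C → rt
Reagents that add atoms: N-bromosuccinimide, O=C1CCC(=O)N1Br
Why: Electrophilic aromatic bromination, for which C8 is the more reactive of the two free positions of ring D in benzylated flavan-3-ols at low temperature.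

Step 7
Reactants: 11 8-bromo-5,7,3',4'-tetra-O-benzyl-(−)-epicatechin
Product: 12 8-bromo-3,5,7,3',4'-penta-O-benzyl-(−)-epicatechin
Conditions: NaH, BnBr, DMF, 0 °C → rt
Reagents that add atoms: benzyl bromide, BrCc1ccccc1
Why: Williamson etherification of the alkoxide masks the last OH before the organolithium step without touching a stereocentre.

Step 8
Reactants: 13 4-(benzyloxy)benzaldehyde
Product: 14 (E)-3-[4-(benzyloxy)phenyl]-N-methoxy-N-methylprop-2-enamide
Conditions: (EtO)2P(O)CH2C(O)N(OMe)Me, NaH, THF, 0 °C → rt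
Reagents that add atoms: diethyl [2-(methoxy(methyl)amino)-2-oxoethyl]phosphonate, CCOP(=O)(CC(=O)N(C)OC)OCC
Why: Horner–Wadsworth–Emmons olefination with a stabilised phosphonate should give the E alkene.

Step 9
Reactants: 12 8-bromo-3,5,7,3',4'-penta-O-benzyl-(−)-epicatechin; 14 (E)-3-[4-(benzyloxy)phenyl]-N-methoxy-N-methylprop-2-enamide
Product: 17 (E)-1-(3,5,7,3',4'-penta-O-benzylepicatechin-8-yl)-3-[4-(benzyloxy)phenyl]prop-2-en-1-one, via 8-lithio species 15 (not isolated), via tetrahedral lithium adduct 16 (not isolated)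
Conditions: 12, n-BuLi, THF, −78 °C; then 14, −78 → 0 °C; H2O
Reagents that add atoms: n-butyllithium, [Li]CCCC (lithium, in 15 and 16 only)
Why: Bromine–lithium exchange followed by a Weinreb ketone synthesis, in which the chelated adduct 16 blocks over-addition and 1,2-attack leaves the E alkene and the (2R,3R) centres unchanged.

Step 10
Reactants: 8 5-(benzyloxy)-3-bromo-2-(trimethylsilyl)phenyl trifluoromethanesulfonate; 17 (E)-1-(3,5,7,3',4'-penta-O-benzylepicatechin-8-yl)-3-[4-(benzyloxy)phenyl]prop-2-en-1-one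
Product: 21 5-bromo-7,4'-bis(benzyloxy)-4-(penta-O-benzylepicatechin-8-yl)flav-3-ene as both C2 epimers, via aryne 18 (not isolated), via benzoxete 19 (not isolated), via ortho-quinone methide 20 (not isolated)
Conditions: CsF, MeCN–toluene (1:1), 4 Å MS, 40 °C, concentrated in 17, slow addition of excess 8
Reagents that add atoms: none
Why: Proposed new method: Fluoride removes the silyl group of 8 and triflate leaves to give aryne 18, whose triple bond is distorted by the adjacent C–Br, so the carbonyl oxygen of 17 (electron-rich through its 4-benzyloxystyryl and trialkoxyaryl donors) should bond to the carbon remote from bromine (O1–C8a), and the aryl anion next to bromine should collapse on the oxocarbenium carbon (C4–C4a) to give benzoxete 19. Strain-driven 4π opening of 19 gives ortho-quinone methide 20, whose exocyclic bond should rotate easily because of its phenoxide/diarylallyl-cation character, so the styryl arm can reach the s-cis geometry. Ring C then closes by thermal disrotatory oxa-6π electrocyclisation (O1–C2), driven by rearomatisation of ring A, and since the aryl arm cannot cyclise without losing aromaticity both geometries of 20 should drain to 21. The closest known reaction type is the formal [2+2] addition of arynes to the C=O of formamides and of α,β-unsaturated aldehydes, followed by the same opening and closure to 2H-chromenes; an aryl vinyl ketone has not been shown to react this way. C2 is the only new stereocentre and nothing controls it (the lower unit is remote), so both epimers are expected and both are carried on because C2 is reset in step 14. The step needs regioselectivity, secured by the C5 bromine against a weak opposing inductive effect of the 7-benzyloxy group, and chemoselectivity for C=O over the styryl C=C, favoured by the polarised haloaryne, the high enone concentration and the slow aryne release.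

Step 11
Reactants: 21 5-bromo-7,4'-bis(benzyloxy)-4-(penta-O-benzylepicatechin-8-yl)flav-3-ene
Product: 23 7,4'-bis(benzyloxy)-4-(penta-O-benzylepicatechin-8-yl)flav-3-ene as both C2 epimers, via 5-lithio flav-3-ene 22 (not isolated)
Conditions: n-BuLi, THF, −78 °C, short contact; MeOH
Reagents that add atoms: n-butyllithium, [Li]CCCC (lithium, in 22 only)
Why: Bromine–lithium exchange (faster than any deprotonation at −78 °C) and protonation remove the bromine now, because its peri contact would force the C4 aryl group pseudo-axial once C4 is sp3 and so oppose the 2,4-cis arrangement needed in step 14.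

Step 12
Reactants: 23 7,4'-bis(benzyloxy)-4-(penta-O-benzylepicatechin-8-yl)flav-3-ene
Product: 25 2,3-trans-3,4-trans-7,4'-bis(benzyloxy)-4-(penta-O-benzylepicatechin-8-yl)flavan-3-ol as two diastereomers, via C3 alkylborane 24 (not isolated)
Conditions: BH3·THF, THF, 0 °C → rt; H2O2, aq NaOH, 0 °C
Reagents that add atoms: borane–tetrahydrofuran, B.C1CCOC1 (boron, in 24 only); hydrogen peroxide, OO
Why: Hydroboration–oxidation places boron on the less substituted C3 (away from the diaryl-substituted C4) by syn addition anti to the C2 aryl group, and the resulting trans,trans configuration does not matter because C3 is oxidised and C2 and C4 are equilibrated later.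

Step 13
Reactants: 25 2,3-trans-3,4-trans-7,4'-bis(benzyloxy)-4-(penta-O-benzylepicatechin-8-yl)flavan-3-ol
Product: 26 7,4'-bis(benzyloxy)-4-(penta-O-benzylepicatechin-8-yl)flavan-3-one as a mixture of C2 and C4 epimers
Conditions: Dess–Martin periodinane, CH2Cl2, rt
Reagents that add atoms: none
Why: Dess–Martin oxidation is the established near-neutral way from benzylated flavan-3-ols to flavan-3-ones and spares benzyl ethers and electron-rich arenes.

Step 14
Reactants: 26 7,4'-bis(benzyloxy)-4-(penta-O-benzylepicatechin-8-yl)flavan-3-one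
Product: 28 (2R,3R,4S)-7,4'-bis(benzyloxy)-4-(penta-O-benzylepicatechin-8-yl)flavan-3-ol (2,3-cis-3,4-cis), via (2R,4S)-ketone epimer 27 (not isolated)
Conditions: RuCl(p-cymene)[(S,S)-TsDPEN] (cat.), HCO2H–Et3N (1:2), THF, 40 °C, Ar
Reagents that add atoms: none
Why: Proposed new method: Et3N should interconvert the C2 and C4 epimers of 26 through the two enols faster than the ketone is reduced, while the chiral ruthenium hydride transfers hydride and proton through the usual six-membered outer-sphere transition state preferentially to the 2,4-cis epimer 27, entering C3 anti to both pseudo-equatorial aryl groups, so that C3 becomes R with an axial hydroxyl and C2 (R) and C4 (S) are fixed with it as the all-cis triad; the closest known reaction types are Noyori–Ikariya transfer hydrogenation with dynamic kinetic resolution of isoflavanones and 2-arylcycloalkanones to cis alcohols and the hydrogenative dynamic kinetic resolution of α,α'-disubstituted cycloalkanones to all-cis alcohols, whereas a flavan-3-one with two labile benzylic centres has not been shown.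

Step 15
Reactants: 28 (2R,3R,4S)-7,4'-bis(benzyloxy)-4-(penta-O-benzylepicatechin-8-yl)flavan-3-ol
Product: 29 (2R,3R,4S)-2-(4-hydroxyphenyl)-4-[(2R,3R)-2-(3,4-dihydroxyphenyl)-3,5,7-trihydroxychroman-8-yl]chromane-3,7-diol (target)
Conditions: H2 (1 atm), Pd(OH)2/C, THF–MeOH, rt
Reagents that add atoms: none
Why: Catalytic hydrogenolysis should cleave all seven benzyl ethers, while the cyclic C2–O1 bonds, the C4–C8 link and the five stereocentres are not affected at one atmosphere.

Compound list
1 | 3,5-dibromophenol | Oc1cc(Br)cc(Br)c1 | starting material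
2 | 1-(benzyloxy)-3,5-dibromobenzene | Brc1cc(Br)cc(OCc2ccccc2)c1 | intermediate
3 | [4-(benzyloxy)-2,6-dibromophenyl]lithium | [Li]c1c(Br)cc(OCc2ccccc2)cc1Br | intermediate (not isolated)
4 | [4-(benzyloxy)-2,6-dibromophenyl]trimethylsilane | C[Si](C)(C)c1c(Br)cc(OCc2ccccc2)cc1Br | intermediate
5 | [5-(benzyloxy)-3-bromo-2-(trimethylsilyl)phenyl]lithium | [Li]c1cc(OCc2ccccc2)cc(Br)c1[Si](C)(C)C | intermediate (not isolated)
6 | dimethyl [5-(benzyloxy)-3-bromo-2-(trimethylsilyl)phenyl]boronate | COB(OC)c1cc(OCc2ccccc2)cc(Br)c1[Si](C)(C)C | intermediate (not isolated)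
7 | 5-(benzyloxy)-3-bromo-2-(trimethylsilyl)phenol | Oc1cc(OCc2ccccc2)cc(Br)c1[Si](C)(C)C | intermediate
8 | 5-(benzyloxy)-3-bromo-2-(trimethylsilyl)phenyl trifluoromethanesulfonate | C[Si](C)(C)c1c(Br)cc(OCc2ccccc2)cc1OS(=O)(=O)C(F)(F)F | intermediate
9 | (−)-epicatechin, (2R,3R) | O[C@@H]1Cc2c(O)cc(O)cc2O[C@@H]1c1ccc(O)c(O)c1 | starting material
10 | 5,7,3',4'-tetra-O-benzyl-(−)-epicatechin | c1c(OCc3ccccc3)cc(OCc3ccccc3)c2c1O[C@H](c1ccc(OCc3ccccc3)c(OCc3ccccc3)c1)[C@H](O)C2 | intermediate
11 | 8-bromo-5,7,3',4'-tetra-O-benzyl-(−)-epicatechin | Brc1c(OCc3ccccc3)cc(OCc3ccccc3)c2c1O[C@H](c1ccc(OCc3ccccc3)c(OCc3ccccc3)c1)[C@H](O)C2 | intermediate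
12 | 8-bromo-3,5,7,3',4'-penta-O-benzyl-(−)-epicatechin | Brc1c(OCc3ccccc3)cc(OCc3ccccc3)c2c1O[C@H](c1ccc(OCc3ccccc3)c(OCc3ccccc3)c1)[C@H](OCc1ccccc1)C2 | intermediate
13 | 4-(benzyloxy)benzaldehyde | O=Cc1ccc(OCc2ccccc2)cc1 | starting material
14 | (E)-3-[4-(benzyloxy)phenyl]-N-methoxy-N-methylprop-2-enamide | CON(C)C(=O)/C=C/c1ccc(OCc2ccccc2)cc1 | intermediate
15 | 8-lithio-3,5,7,3',4'-penta-O-benzylepicatechin | [Li]c1c(OCc3ccccc3)cc(OCc3ccccc3)c2c1O[C@H](c1ccc(OCc3ccccc3)c(OCc3ccccc3)c1)[C@H](OCc1ccccc1)C2 | intermediate (not isolated)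
16 | lithium alkoxide of the tetrahedral Weinreb adduct (carbinol carbon undefined) | [Li]OC(/C=C/c1ccc(OCc3ccccc3)cc1)(N(C)OC)c1c(OCc3ccccc3)cc(OCc3ccccc3)c2c1O[C@H](c1ccc(OCc3ccccc3)c(OCc3ccccc3)c1)[C@H](OCc1ccccc1)C2 | intermediate (not isolated)
17 | (E)-1-(3,5,7,3',4'-penta-O-benzylepicatechin-8-yl)-3-[4-(benzyloxy)phenyl]prop-2-en-1-one | O=C(/C=C/c1ccc(OCc3ccccc3)cc1)c1c(OCc3ccccc3)cc(OCc3ccccc3)c2c1O[C@H](c1ccc(OCc3ccccc3)c(OCc3ccccc3)c1)[C@H](OCc1ccccc1)C2 | intermediate
18 | 3-bromo-5-(benzyloxy)benzyne | BrC1=CC(OCc2ccccc2)=CC#C1 | intermediate (not isolated)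
19 | benzoxete from 18 and the C=O of 17 (sp3 carbon undefined) | Brc1cc(OCc3ccccc3)cc2OC(/C=C/c3ccc(OCc4ccccc4)cc3)(c3c(OCc4ccccc4)cc(OCc4ccccc4)c4c3O[C@H](c3ccc(OCc5ccccc5)c(OCc5ccccc5)c3)[C@H](OCc3ccccc3)C4)c12 | intermediate (not isolated)
20 | ortho-quinone methide (exocyclic C4a=C4 geometry mobile) | O=C1C=C(OCc2ccccc2)C=C(Br)C1=C(/C=C/c1ccc(OCc2ccccc2)cc1)c1c(OCc3ccccc3)cc(OCc3ccccc3)c2c1O[C@H](c1ccc(OCc3ccccc3)c(OCc3ccccc3)c1)[C@H](OCc1ccccc1)C2 | intermediate (not isolated)
21 | 5-bromo-7,4'-bis(benzyloxy)-4-(penta-O-benzylepicatechin-8-yl)flav-3-ene, both C2 epimers | Brc1cc(OCc3ccccc3)cc2OC(c3ccc(OCc4ccccc4)cc3)C=C(c3c(OCc4ccccc4)cc(OCc4ccccc4)c4c3O[C@H](c3ccc(OCc5ccccc5)c(OCc5ccccc5)c3)[C@H](OCc3ccccc3)C4)c12 | intermediate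
22 | 5-lithio-7,4'-bis(benzyloxy)-4-(penta-O-benzylepicatechin-8-yl)flav-3-ene | [Li]c1cc(OCc3ccccc3)cc2OC(c3ccc(OCc4ccccc4)cc3)C=C(c3c(OCc4ccccc4)cc(OCc4ccccc4)c4c3O[C@H](c3ccc(OCc5ccccc5)c(OCc5ccccc5)c3)[C@H](OCc3ccccc3)C4)c12 | intermediate (not isolated)
23 | 7,4'-bis(benzyloxy)-4-(penta-O-benzylepicatechin-8-yl)flav-3-ene, both C2 epimers | c1cc(OCc3ccccc3)cc2OC(c3ccc(OCc4ccccc4)cc3)C=C(c3c(OCc4ccccc4)cc(OCc4ccccc4)c4c3O[C@H](c3ccc(OCc5ccccc5)c(OCc5ccccc5)c3)[C@H](OCc3ccccc3)C4)c12 | intermediate
24 | C3 alkylborane, 2,3-trans-3,4-trans (upper-unit centres left open: two diastereomers) | c1cc(OCc3ccccc3)cc2OC(c3ccc(OCc4ccccc4)cc3)C(B)C(c3c(OCc4ccccc4)cc(OCc4ccccc4)c4c3O[C@H](c3ccc(OCc5ccccc5)c(OCc5ccccc5)c3)[C@H](OCc3ccccc3)C4)c12 | intermediate (not isolated)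
25 | 2,3-trans-3,4-trans-7,4'-bis(benzyloxy)-4-(penta-O-benzylepicatechin-8-yl)flavan-3-ol (upper-unit centres left open: two diastereomers) | c1cc(OCc3ccccc3)cc2OC(c3ccc(OCc4ccccc4)cc3)C(O)C(c3c(OCc4ccccc4)cc(OCc4ccccc4)c4c3O[C@H](c3ccc(OCc5ccccc5)c(OCc5ccccc5)c3)[C@H](OCc3ccccc3)C4)c12 | intermediate
26 | 7,4'-bis(benzyloxy)-4-(penta-O-benzylepicatechin-8-yl)flavan-3-one, C2 and C4 epimers | c1cc(OCc3ccccc3)cc2OC(c3ccc(OCc4ccccc4)cc3)C(=O)C(c3c(OCc4ccccc4)cc(OCc4ccccc4)c4c3O[C@H](c3ccc(OCc5ccccc5)c(OCc5ccccc5)c3)[C@H](OCc3ccccc3)C4)c12 | intermediate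
27 | (2R,4S)-epimer of 26 (2,4-cis) | c5ccccc5COc1ccc([C@H]2Oc3cc(OCc5ccccc5)ccc3[C@@H](c3c(OCc5ccccc5)cc(OCc5ccccc5)c4c3O[C@H](c3ccc(OCc5ccccc5)c(OCc5ccccc5)c3)[C@H](OCc3ccccc3)C4)C2=O)cc1 | intermediate (not isolated)
28 | (2R,3R,4S)-7,4'-bis(benzyloxy)-4-(penta-O-benzylepicatechin-8-yl)flavan-3-ol | c5ccccc5COc1ccc([C@H]2Oc3cc(OCc5ccccc5)ccc3[C@@H](c3c(OCc5ccccc5)cc(OCc5ccccc5)c4c3O[C@H](c3ccc(OCc5ccccc5)c(OCc5ccccc5)c3)[C@H](OCc3ccccc3)C4)[C@H]2O)cc1 | intermediate
29 | (2R,3R,4S)-2-(4-hydroxyphenyl)-4-[(2R,3R)-2-(3,4-dihydroxyphenyl)-3,5,7-trihydroxychroman-8-yl]chromane-3,7-diol | Oc1ccc([C@H]2Oc3cc(O)ccc3[C@@H](c3c(O)cc(O)c4c3O[C@H](c3ccc(O)c(O)c3)[C@H](O)C4)[C@H]2O)cc1 | target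

Total step count: 15. Longest linear sequence: 10 steps (5, 6, 7, 9, 10, 11, 12, 13, 14, 15). The branch through steps 1–4 and 10–15 is equally long.

Steps most likely to fail

Step 10. The aryne may be consumed by Diels–Alder addition across the styryl unit or by [4+2] addition across O=C–C=C. Closure of the aryl anion on the crowded carbonyl carbon may also be too slow, so that the adduct is lost by protonation. The fallback gives up the aryne and builds ring C first, setting out from 12 and 13 and returning at 23.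
- Commercial 4'-benzyloxy-2'-hydroxyacetophenone (CC(=O)c1ccc(OCc2ccccc2)cc1O) and 13 are joined by Claisen–Schmidt condensation (KOH, EtOH) to 4,4'-bis(benzyloxy)-2'-hydroxychalcone F1.
- Oxa-Michael closure (NaOAc, EtOH, reflux) gives racemic 7,4'-bis(benzyloxy)flavanone F2.
- Aryllithium 15, made from 12 with n-BuLi as in step 9, is added to F2 at −78 °C in the presence of LaCl3·2LiCl, which activates the carbonyl group and suppresses enolisation. This gives the tertiary 4-arylflavan-4-ol F3.
- Mild acid-catalysed dehydration (pyridinium tosylate, toluene, warm) gives 23.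

Step 14. Hydride transfer to a ketone flanked by two aryl-bearing carbons may be slow, epimerisation at C2 may lag behind reduction, and a 2,4-trans epimer or the wrong 2,4-cis form may be reduced. The fallback replaces catalyst control by substrate control plus recycling, setting out from 26 and returning at 28.
- 26 is equilibrated with DBU in THF and reduced with LiBH(s-Bu)3 and LiBr in THF at −78 °C. This is the established equatorial hydride delivery that turns flavan-3-ones into 2,3-cis flavan-3-ols.
- The reduction should give 28 together with the (2S,3S,4R) all-cis diastereomer F4.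
- The two differ as diastereomers through the lower unit and are separated by chromatography.
- F4 is returned to 26 by Dess–Martin oxidation and equilibrated again.

Step 12. Borane may add only sluggishly to the crowded trisubstituted alkene, and the C3 borane may lose the β-aryloxy group with opening of ring C. The fallback avoids boron, setting out from 23 and returning at 26, so that step 13 is also bypassed.
- Epoxidation with dimethyldioxirane (acetone–CH2Cl2, −20 °C) gives the 3,4-epoxy-4-arylflavan F5.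
- Catalytic BF3·OEt2 (CH2Cl2, −78 °C) opens F5 at the diaryl-stabilised C4.
- A Meinwald rearrangement with a 1,2-hydride shift from C3 to C4 then gives 26.

Further compounds
F1 | step 10 | 4,4'-bis(benzyloxy)-2'-hydroxychalcone | O=C(/C=C/c1ccc(OCc2ccccc2)cc1)c1ccc(OCc2ccccc2)cc1O
F2 | step 10 | racemic 7,4'-bis(benzyloxy)flavanone | O=C1CC(c2ccc(OCc3ccccc3)cc2)Oc2cc(OCc3ccccc3)ccc12
F3 | step 10 | 7,4'-bis(benzyloxy)-4-(penta-O-benzylepicatechin-8-yl)flavan-4-ol (C2 and C4 undefined) | OC1(c3c(OCc4ccccc4)cc(OCc4ccccc4)c4c3O[C@H](c3ccc(OCc5ccccc5)c(OCc5ccccc5)c3)[C@H](OCc3ccccc3)C4)CC(c3ccc(OCc4ccccc4)cc3)Oc2cc(OCc3ccccc3)ccc12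
F4 | step 14 | (2S,3S,4R)-7,4'-bis(benzyloxy)-4-(penta-O-benzylepicatechin-8-yl)flavan-3-ol | c5ccccc5COc1ccc([C@@H]2Oc3cc(OCc5ccccc5)ccc3[C@H](c3c(OCc5ccccc5)cc(OCc5ccccc5)c4c3O[C@H](c3ccc(OCc5ccccc5)c(OCc5ccccc5)c3)[C@H](OCc3ccccc3)C4)[C@@H]2O)cc1
F5 | step 12 | 3,4-epoxy-7,4'-bis(benzyloxy)-4-(penta-O-benzylepicatechin-8-yl)flavan (upper-unit centres undefined) | c1cc(OCc3ccccc3)cc2OC(c3ccc(OCc4ccccc4)cc3)C3OC3(c3c(OCc4ccccc4)cc(OCc4ccccc4)c4c3O[C@H](c3ccc(OCc5ccccc5)c(OCc5ccccc5)c3)[C@H](OCc3ccccc3)C4)c12
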